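All constants are made up.

6.0 min looks long for this flask: the electrophile's half-life by its reaction with nucleophile alone, other concentrations as charged, is 0.14 min.

electrophile 0.050 M; nucleophile 1.50 equiv; buffer base 3.00 equiv; buffer acid 0.100 equiv; time 6.0 min

    electrophile + nucleophile → acid + target + leaving group (k1 = 1.1 /M/s)
    protonated nucleophile ⇌ nucleophile + acid, settled at all times (K2 = 1.6 × 10⁻¹⁰ M)
    buffer acid ⇌ buffer base + acid, settled at all times (K3 = 2.5 × 10⁻⁵ M)
    2 nucleophile → self-condensation product (k4 = 0.075 /M/s)
    nucleophile + target ⇌ idle adduct, settled at all times (K5 = 120 /M)
    crystals ⇌ leaving group, rate k6*(cs6 - [leaving group]) while solid is left; crystals form when [leaving group] > cs6 (cs6 = 1.0 mM, k6 = 0.22 /s)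

- acid is the free proton; pH is minus the decimal logarithm of its molar concentration
- for target the idle adduct is counted in
- for leaving group the crystals are counted in
- two of one species on the left: rate k times its square, two consumed each time
- as a solid, counted per litre of solution: crystals
- run time (flask): 6.0 min

* part of the electrophile that has reacted at 6.0 min
* pH of the solution at 6.0 min

The neighbour flask with 0.400 equiv of buffer acid looks nearly the same as the main flask: it has the same nucleophile and the same buffer base. My reckoning for both follows the proton.

1. Each turn of the main reaction frees a proton. In the main flask at the start, nucleophile takes it over buffer base by 70600 to one, so you pay two nucleophile per turn.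
2. Buffer acid spends nucleophile the same way, one each, before any turn.
3. Charged nucleophile less charged buffer acid, divided by two, gives 70.0% of the electrophile in the main flask. Call this the nucleophile ceiling: the conversion the nucleophile can pay for while protons land on it. It makes nucleophile the limiting reagent. The neighbour's ceiling is lower, 55.0%.
4. Self-condensation draws on the same nucleophile. In the main flask at the start, the main reaction uses nucleophile 5.3 times as fast. Hold that ratio for the whole run, and each turn costs two nucleophile plus its inverse, giving 63.9%. The neighbour's ratio, reckoned from its free nucleophile, is 6.67, giving 51.2%.
5. That ratio goes as electrophile over free nucleophile, and a turn takes two nucleophile against one electrophile, so it climbs and the true loss is smaller. I commit to between 63.9% and 70.0% for the main flask, and between 51.2% and 55.0% for the neighbour. I expect the neighbour to end lower because its ceiling stands lower.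

My bracket gives no pH, which needs the small free nucleophile left. The forecast gives 66.2% and pH 7.5, reasoning that “Each turn therefore removes two nucleophiles”. Its conversion lies inside my bracket.

The main flask gives 66.3% at pH 7.45. With self-condensation struck out, it gives 69.1%, which is 0.9 percentage points under its ceiling of 70.0%. The neighbour flask reaches 53.5%, which is 1.5 points under its ceiling of 55.0%.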